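**Plan**

1. Retrosynthesis cuts, in this order: the two aryl C–CHO bonds (late double C–H formylation of the only two free arene positions); the C1′–H bond (back to a 4-phenylchroman-4-ol); then the C5–C1′ bond, with an oxygen put back between C5 and C1′ (reverse [1,2]-Wittig shift). This turns the chroman into a seven-membered 1,4-benzodioxepine, which is opened at aryl–O(C4) and at O–C1′ to a benzhydrol and the syn-4,5-diol of the terpene.
2. Forward: the nine- and four-membered carbocycles come with the terpene; the dioxepine is closed on the diol (benzhydryl ether, then aryl ether); the key step contracts it by one atom to the pyran ring of the chroman; the arene is finished last.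
3. Enabling feature: C1′ is doubly benzylic and bears the ring oxygen, so it is the one site that is lithiated; O–C5 then breaks and C5 re-bonds to C1′. The oxygen expelled from the ring stays on C1′ as a helper hydroxyl, removed by ionic hydrogenation.
4. Stereochemistry: C1 and C9 come from the terpene; C4 and C5 from suprafacial osmylation of the strained E-C4=C5 alkene on its open face; C5 is retained in the 1,2-shift; C1′ is stereoconvergent (both epimers pass through one carbanion, then one cation) and is fixed by hydride delivery anti to C6 and the C4 methyl.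

Key step: step 5

Assumption: the (1S,9R) cyclobutane centres of the target are those of (+)-β-caryophyllene, the antipode of the clove-oil terpene; compound 1 is taken to be purchasable as this enantiomer (the same route on (−)-β-caryophyllene would give the mirror image of the target).

Numbering used in names: caryophyllane C1–C11 (C4 bears the methyl, C8 the methylidene, C11 the gem-dimethyl); C1′ is the phenyl-bearing carbon.

**Step 1**
Reactants: 1 (+)-β-caryophyllene
Product: 2 (1S,4S,5S,9R)-4,11,11-trimethyl-8-methylidenebicyclo[7.2.0]undecane-4,5-diol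
Conditions: K2OsO2(OH)4 (2 mol%), NMO (1.1 equiv), acetone/H2O, 0 °C
Reagents that add atoms: N-methylmorpholine N-oxide (C[N+]1([O-])CCOCC1); water (O)
Why: Upjohn dihydroxylation: osmium tetroxide should add suprafacially to the strained, more electron-rich trisubstituted E-C4=C5 alkene in preference to the 1,1-disubstituted one, on the open outer face that peracids also take, setting C4 and C5 as (4S,5S) with both oxygens on the face the target needs.

**Step 2**
Reactants: 3 2-bromo-4,6-dimethoxybenzaldehyde; 4 phenylmagnesium bromide
Product: 5 (2-bromo-4,6-dimethoxyphenyl)(phenyl)methanol (racemic)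
Conditions: THF, 0 °C; aq. NH4Cl
Reagents that add atoms: none
Why: Grignard addition to the aldehyde (aryl bromide and methyl ethers are inert at 0 °C); the carbinol centre needs no control because it is planarised in steps 5 and 6.

**Step 3**
Reactants: 2 syn-diol; 5 benzhydrol
Product: 6 5-O-[(2-bromo-4,6-dimethoxyphenyl)(phenyl)methyl] ether of 2 (C4–OH free; both C1′ epimers)
Conditions: CSA (5 mol%), 4 Å MS, CH2Cl2, 0 → 23 °C
Reagents that add atoms: none
Why: Acid-catalysed SN1 etherification through the 2,4-dimethoxy-stabilised benzhydryl cation, which should be taken by the secondary C5–OH and not by the hindered tertiary C4–OH; the C1′ epimers are carried on together.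

**Step 4**
Reactants: 6 bromoaryl benzhydryl ether
Product: 7 6,8-dimethoxy-5-phenyl-2,3-dihydro-5H-1,4-benzodioxepine fused at C2–C3 to caryophyllane C4–C5 (aryl O on C4, benzhydryl O on C5; 1S,4S,5S,9R; both C1′ epimers)
Conditions: Pd(OAc)2 (5 mol%), 2-(di-tert-butylphosphino)-1,1′-binaphthyl (6 mol%), Cs2CO3, toluene, 80 °C
Reagents that add atoms: none
Why: Buchwald–Hartwig-type intramolecular C–O coupling: the tertiary alkoxide has no hydrogen on its carbinol carbon, so β-hydride elimination is impossible and C–O reductive elimination should close the seven-membered ring with C4 untouched.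

**Step 5**
Reactants: 7 benzodioxepine
Product: 9 5,7-dimethoxy-4-phenylchroman-4-ol fused at C2–C3 to caryophyllane C4–C5 (O on C4, C1′ on C5; 1S,4S,5R,9R; both C1′ epimers), via C1′-lithio benzodioxepine 8 (not isolated)
Conditions: n-BuLi (2 equiv), THF, −78 → 23 °C; then H2O
Reagents that add atoms: none
Why: [1,2]-Wittig rearrangement run as a ring contraction: n-BuLi removes C1′–H, the only proton that is both doubly benzylic and α to oxygen, and on warming the O–C5 bond of 8 homolyses to a tethered ketyl radical anion/C5 radical pair that recombines at C1′. The closest known reaction type is the ring-contracting [1,2]-Wittig shift of cyclic benzylic and allylic ethers to cycloalkanols. The six-membered pyran ring closes by collapse of this radical pair (C5–C1′ bond formation inside the former seven-membered ring), and the oxygen that leaves the ring stays on C1′ as a lithium alkoxide. C5 should keep its configuration because the caged pair recombines on the face the oxygen has just left, faster than the nine-membered ring can turn the C5 radical over; C4 is a spectator, and the new C1′ carbinol centre is left uncontrolled because step 6 planarises it. The step needs site-selective lithiation and 1,2-shift in preference to α′,β-elimination: the first is secured by the acidity of C1′–H (any aryl lithiation between the methoxy groups is undone on quench), the second by generating the stabilised carbanion cold and warming slowly. Both C1′ epimers of 7 converge on the same carbanion.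

**Step 6**
Reactants: 9 chroman-4-ol
Product: 11 (1S,4S,5R,9R,1′R)-5,7-dimethoxy-4-phenylchroman fused as in 9 (the di-O-methyl, bis-deformyl target), via chroman-4-ylium cation 10 (not isolated)
Conditions: Et3SiH (5 equiv), BF3·OEt2 (0.2 equiv), CH2Cl2, −78 → −30 °C
Reagents that add atoms: none
Why: Ionic hydrogenation (Kursanov–Parnes): both carbinol epimers ionise to the same planar 2,4,6-trioxygenated diarylmethyl cation 10, and silane hydride should enter anti to C6 on the adjacent carbon and anti to the C4 methyl, that is on the H-5 face, giving (1′R); excess silane at low temperature is meant to intercept the cation before E1 loss of H-5.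

**Step 7**
Reactants: 11 dimethoxy chroman
Product: 12 (1S,4S,5R,9R,1′R)-5,7-dihydroxy-4-phenylchroman fused as in 9 (bis-deformyl target)
Conditions: MeMgI (excess), Et2O removed, neat, 160 °C; aq. NH4Cl
Reagents that add atoms: none
Why: Methyl ether cleavage by methylmagnesium iodide (iodide SN2 on the magnesium-bound methyl ether) is precedented for resorcinol dimethyl ethers that carry a tertiary chroman ether and acid-labile alkenes; neither of these can react by SN2 and no acid is present.

**Step 8**
Reactants: 12 dihydroxy chroman
Product: 14 psidial A as drawn, (1S,4S,5R,9R,1′R), via bis-iminium salt 13 (not isolated)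
Conditions: POCl3 (2.5 equiv), DMF (2.5 equiv), EtOAc, 0 → 23 °C; then H2O, 50 °C
Reagents that add atoms: N,N-dimethylformamide (CN(C)C=O); water (O)
Why: Vilsmeier–Haack double formylation: the two remaining arene C–H positions (C6 and C8 of the chroman) are each ortho/para to three oxygen substituents, so the chloroiminium ion should attack both, and hydrolysis of 13 releases the dialdehyde without touching a stereocentre.

**Compound list**

1 | (+)-β-caryophyllene, (1S,4E,9R)-4,11,11-trimethyl-8-methylidenebicyclo[7.2.0]undec-4-ene | C/C1=C\CCC(=C)[C@@H]2CC(C)(C)[C@H]2CC1 | starting material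
2 | (1S,4S,5S,9R)-4,11,11-trimethyl-8-methylidenebicyclo[7.2.0]undecane-4,5-diol | C=C1CC[C@H](O)[C@](O)(C)CC[C@H]2[C@H]1CC2(C)C | intermediate
3 | 2-bromo-4,6-dimethoxybenzaldehyde | COc1cc(OC)c(C=O)c(Br)c1 | starting material
4 | phenylmagnesium bromide | Br[Mg]c1ccccc1 | starting material
5 | (2-bromo-4,6-dimethoxyphenyl)(phenyl)methanol, racemic | COc1cc(OC)c(C(O)c2ccccc2)c(Br)c1 | intermediate
6 | 5-O-[(2-bromo-4,6-dimethoxyphenyl)(phenyl)methyl] ether of 2, both C1′ epimers | C=C1CC[C@H](OC(c2ccccc2)c2c(Br)cc(OC)cc2OC)[C@](O)(C)CC[C@H]2[C@H]1CC2(C)C | intermediate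
7 | caryophyllane-fused 6,8-dimethoxy-5-phenyl-2,3-dihydro-5H-1,4-benzodioxepine (1S,4S,5S,9R), both C1′ epimers | C=C1CC[C@@H]2OC(c3ccccc3)c3c(OC)cc(OC)cc3O[C@@]2(C)CC[C@H]2[C@H]1CC2(C)C | intermediate
8 | C1′-lithio derivative of 7 | C=C1CC[C@@H]2OC([Li])(c3ccccc3)c3c(OC)cc(OC)cc3O[C@@]2(C)CC[C@H]2[C@H]1CC2(C)C | intermediate
9 | caryophyllane-fused 5,7-dimethoxy-4-phenylchroman-4-ol (1S,4S,5R,9R), both C1′ epimers | C=C1CC[C@@H]2C(O)(c3ccccc3)c3c(OC)cc(OC)cc3O[C@@]2(C)CC[C@H]2[C@H]1CC2(C)C | intermediate
10 | 5,7-dimethoxy-4-phenylchroman-4-ylium hydroxytrifluoroborate | C=C1CC[C@@H]2[C+](c3ccccc3)c3c(OC)cc(OC)cc3O[C@@]2(C)CC[C@H]2[C@H]1CC2(C)C.O[B-](F)(F)F | intermediate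
11 | (1S,4S,5R,9R,1′R)-5,7-dimethoxy-4-phenylchroman fused at C2–C3 to caryophyllane C4–C5 | C=C1CC[C@@H]2[C@H](c3ccccc3)c3c(OC)cc(OC)cc3O[C@@]2(C)CC[C@H]2[C@H]1CC2(C)C | intermediate
12 | (1S,4S,5R,9R,1′R)-5,7-dihydroxy-4-phenylchroman fused as in 11 | C=C1CC[C@@H]2[C@H](c3ccccc3)c3c(O)cc(O)cc3O[C@@]2(C)CC[C@H]2[C@H]1CC2(C)C | intermediate
13 | 6,8-bis(dimethyliminiomethyl) derivative of 12, dichloride | C=C1CC[C@@H]2[C@H](c3ccccc3)c3c(O)c(C=[N+](C)C)c(O)c(C=[N+](C)C)c3O[C@@]2(C)CC[C@H]2[C@H]1CC2(C)C.[Cl-].[Cl-] | intermediate
14 | psidial A as drawn, (1S,4S,5R,9R,1′R)-5,7-dihydroxy-4-phenylchroman-6,8-dicarbaldehyde fused as in 11 | C=C1CC[C@@H]2[C@H](c3ccccc3)c3c(O)c(C=O)c(O)c(C=O)c3O[C@@]2(C)CC[C@H]2[C@H]1CC2(C)C | target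

**Step count and risks**

Total: 8 steps. Longest linear sequence: 7 steps (1 → 2 → 6 → 7 → 9 → 11 → 12 → 14).

Steps most likely to fail:

- Step 5. The lithiated ether may collapse by α′,β-syn-elimination (internal proton abstraction at C6 with C5–O cleavage) or the radical pair may recombine with loss of configuration at C5. Fallback, setting out from 1 and returning at 11: 2-[hydroxy(phenyl)methyl]-3,5-dimethoxyphenol F1, made by ortho-selective addition of the bromomagnesium phenoxide of 3,5-dimethoxyphenol to benzaldehyde, is heated with 1 (toluene, sealed tube, 150 °C). Thermal loss of water gives 6-benzylidene-3,5-dimethoxycyclohexa-2,4-dienone (o-quinone methide) F2, whose inverse-demand hetero-Diels–Alder reaction with the strained E-alkene builds the pyran ring directly in its final size; 11 would be separated from its diastereomers.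

- Step 4. C–O reductive elimination to a seven-membered ring from a hindered tertiary alkoxide may be slower than protodebromination. Fallback, setting out from 2 and returning at 7: the C5 hydroxyl is masked as the 5-O-(4-methoxybenzyl) ether F3 (stannylene acetal, then PMBCl/CsF). The free tertiary alkoxide (KH, DMF) then displaces fluoride from (2-fluoro-4,6-dimethoxyphenyl)(phenyl)methanone F4 (from 1-fluoro-3,5-dimethoxybenzene by lithiation between F and OMe at −78 °C and acylation with N-methoxy-N-methylbenzamide) in a carbonyl-activated SNAr reaction, giving the C4 aryl ether ketone F5. DDQ removes the PMB group to give the hydroxy ketone F6, and reductive etherification (Et3SiH, TMSOTf, −78 °C) through the cyclic oxocarbenium ion closes the dioxepine.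

- Step 6. Hydride delivery to the planar cation may show poor facial selectivity, or E1 loss of H-5 may erode C5. Fallback, setting out from 1 and returning at 14: 1, benzaldehyde and 2,4,6-trihydroxybenzene-1,3-dicarbaldehyde are heated in water. Knoevenagel condensation gives 3,5-diformyl-2,4-dihydroxy-6-benzylidenecyclohexa-2,4-dienone (o-quinone methide) F7, and its hetero-Diels–Alder reaction with 1 sets C1′ through the cycloaddition transition state instead of a hydride delivery; 14 would be separated from its C1′ epimer.

**Further compounds**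

F1 | step 5 | 2-[hydroxy(phenyl)methyl]-3,5-dimethoxyphenol | COc1cc(O)c(C(O)c2ccccc2)c(OC)c1
F2 | step 5 | 6-benzylidene-3,5-dimethoxycyclohexa-2,4-dien-1-one | O=C1C=C(OC)C=C(OC)C1=Cc1ccccc1
F3 | step 4 | 5-O-(4-methoxybenzyl) ether of 2 | C=C1CC[C@H](OCc2ccc(OC)cc2)[C@](O)(C)CC[C@H]2[C@H]1CC2(C)C
F4 | step 4 | (2-fluoro-4,6-dimethoxyphenyl)(phenyl)methanone | COc1cc(F)c(C(=O)c2ccccc2)c(OC)c1
F5 | step 4 | 4-O-(2-benzoyl-3,5-dimethoxyphenyl)-5-O-(4-methoxybenzyl) derivative of 2 | C=C1CC[C@H](OCc2ccc(OC)cc2)[C@](Oc2cc(OC)cc(OC)c2C(=O)c2ccccc2)(C)CC[C@H]2[C@H]1CC2(C)C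
F6 | step 4 | 4-O-(2-benzoyl-3,5-dimethoxyphenyl) derivative of 2 | C=C1CC[C@H](O)[C@](Oc2cc(OC)cc(OC)c2C(=O)c2ccccc2)(C)CC[C@H]2[C@H]1CC2(C)C
F7 | step 6 | 5-benzylidene-2,4-dihydroxy-6-oxocyclohexa-1,3-diene-1,3-dicarbaldehyde | O=CC1=C(O)C(C=O)=C(O)C(=Cc2ccccc2)C1=O
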